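The whole construction rests on closing the left oxepane (ring O–C7–C6–C5–C4–C3–C2) last, through its O–C2 bond, when both cyclohexanes and the acetylated right oxepane already exist (biogenetic numbering: C2 = CMe2, C3 = CHOH, C6 = quaternary carbon, C7 = CH–O; right half primed). A (3S)-2,3-epoxide is opened 7-endo by the equatorial C7 hydroxyl: the gem-dimethyl carbon C2 alone can carry positive charge, so oxirane strain is released at C2 while C3 keeps its oxygen as the only free hydroxyl of the target. The precursor is an epoxy alcohol whose left cyclohexane carries the epoxy-homoprenyl chain on C6; both halves derive from one enone and are united by aldol condensation.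

Key step: step 17

Remark on labels: left half C-2 (CMe2), C-3 (CHOH), C-4, C-5, C-6 (quaternary, CH3), C-7 (CH–O), C-8, C-9, C-10 (C=CH2), C-11 (CH), C-12; the right half carries the same numbers with primes (acetates on C-3′ and C-10′); C-12–C-12′ is the ethylene bridge.

Assumption: 1,2:4,5-di-O-isopropylidene-β-L-erythro-2,3-hexodiulo-2,6-pyranose (the L-fructose-derived Shi ketone, enantiomer of the common catalyst) is taken as an available catalyst; it is otherwise made from L-sorbose.

Step 1
Reactants: 1 1,4-dioxaspiro[4.5]dec-6-en-8-one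
Product: 2 7-iodo-1,4-dioxaspiro[4.5]dec-6-en-8-one
Conditions: I2, pyridine, CH2Cl2, 0 °C to rt
Reagents that add atoms: iodine, II
Why: α-Iodination of the enone (conjugate addition of pyridine, iodination of the enolate, elimination) should give the 2-iodoenone, which prepares both the enantioselective reduction and the later introduction of the C-6 methyl; no stereocentre is formed.

Step 2
Reactants: 2 7-iodo-1,4-dioxaspiro[4.5]dec-6-en-8-one
Product: 3 (S)-7-iodo-1,4-dioxaspiro[4.5]dec-6-en-8-ol
Conditions: (R)-1-methyl-3,3-diphenyltetrahydro-1H,3H-pyrrolo[1,2-c][1,3,2]oxazaborole ((R)-Me-CBS, 0.2 equiv), BH3·SMe2, THF, −20 °C; then MeOH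
Reagents that add atoms: none
Why: CBS reduction in which the iodoalkenyl arm acts as the large group, so the (R)-catalyst should deliver hydride to the face that gives the (S)-carbinol, the future C-7.

Step 3
Reactants: 3 (S)-7-iodo-1,4-dioxaspiro[4.5]dec-6-en-8-ol
Product: 4 (S)-tert-butyl[(7-iodo-1,4-dioxaspiro[4.5]dec-6-en-8-yl)oxy]dimethylsilane
Conditions: TBSCl, imidazole, DMF, rt
Reagents that add atoms: tert-butyldimethylsilyl chloride, CC(C)(C)[Si](C)(C)Cl
Why: Imidazole-promoted silylation of the secondary allylic alcohol installs the bulky ether that later directs the conjugate addition, without touching the stereocentre.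

Step 4
Reactants: 4 (S)-tert-butyl[(7-iodo-1,4-dioxaspiro[4.5]dec-6-en-8-yl)oxy]dimethylsilane
Product: 5 (S)-tert-butyldimethyl[(7-methyl-1,4-dioxaspiro[4.5]dec-6-en-8-yl)oxy]silane
Conditions: Me2Zn, Pd(PPh3)4 (5 mol %), THF, 50 °C
Reagents that add atoms: dimethylzinc, C[Zn]C
Why: Negishi coupling of the vinyl iodide under zerovalent palladium catalysis replaces iodine by the future C-6 methyl with the double bond kept in place and the carbinol centre untouched.

Step 5
Reactants: 5 (S)-tert-butyldimethyl[(7-methyl-1,4-dioxaspiro[4.5]dec-6-en-8-yl)oxy]silane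
Product: 6 (S)-4-(tert-butyldimethylsilyloxy)-3-methylcyclohex-2-en-1-one
Conditions: pyridinium p-toluenesulfonate (cat.), acetone/H2O, 50 °C
Reagents that add atoms: water, O
Why: Acid-catalysed hydrolysis of the allylic dioxolane unmasks the ketone in conjugation with the methyl-bearing double bond, while the secondary silyl ether and its stereocentre survive the mild acid.

Step 6
Reactants: 6 (S)-4-(tert-butyldimethylsilyloxy)-3-methylcyclohex-2-en-1-one; 7 5-bromo-2-methylpent-2-ene
Product: 9 silyl enol ether (6S,7S) of the conjugate adduct, via Grignard reagent 8 (not isolated)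
Conditions: 7, Mg, THF, rt; then CuBr·SMe2 (10 mol %), HMPA, TMSCl, 6, THF, −78 °C; Et3N, pentane work-up
Reagents that add atoms: chlorotrimethylsilane, C[Si](C)(C)Cl
Why: Copper-catalysed conjugate addition of the Grignard reagent with in situ O-silylation should create the quaternary C-6 by axial attack anti to the C-7 silyloxy group (methyl cis to the oxygen, chain trans) and store the enolate regiospecifically at C-10/C-11 as its silyl enol ether.

Step 7
Reactants: 9 silyl enol ether (6S,7S)
Product: 11 2-allyl ketone (C-11′ epimers), via lithium enolate 10 (not isolated)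
Conditions: MeLi, THF, 0 °C; then allyl iodide, HMPA, −78 to −20 °C
Reagents that add atoms: allyl iodide, C=CCI
Why: Si–O cleavage by MeLi gives the regiodefined lithium enolate, whose C-allylation puts the two-carbon unit (future C-12′ and C-12) on C-11′; the configuration at C-11′ is not controlled here and is settled in step 10.

Step 8
Reactants: 11 2-allyl ketone (C-11′ epimers)
Product: 12 hydroxy ketone (C-7′ OH free)
Conditions: HF·pyridine, THF, 0 °C to rt
Reagents that add atoms: none
Why: Fluoride-driven desilylation frees the C-7′ hydroxyl that will become the ring oxygen, and no stereocentre is touched.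

Step 9
Reactants: 12 hydroxy ketone
Product: 13 (3′S)-epoxy alcohol
Conditions: L-fructose-derived Shi ketone (0.3 equiv), Oxone (KHSO5), K2CO3, Bu4NHSO4, MeCN/dimethoxymethane/aqueous Na2B4O7 buffer, 0 °C
Reagents that add atoms: potassium peroxymonosulfate (Oxone), [K+].[O-]S(=O)(=O)OO
Why: Shi epoxidation through the chiral dioxirane and a spiro transition state oxidises only the electron-rich trisubstituted alkene (the terminal allyl group reacts far more slowly), and the L-fructose-derived catalyst sets C-3′ as (S) under reagent control.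

Step 10
Reactants: 13 (3′S)-epoxy alcohol
Product: 15 right-half oxepane ketone (3′S,6′S,7′S,11′S), via oxepane ketone epimers 14 (not isolated)
Conditions: (+)-camphor-10-sulfonic acid (0.1 equiv), CH2Cl2, 0 °C; then NaOMe, MeOH, rt
Reagents that add atoms: none
Why: The same acid-triggered hydroxy-epoxide cyclisation as in the key step should close the right oxepane 7-endo at the cation-stabilising C-2′ with C-3′ keeping its (S) oxygen, and methoxide then equilibrates the enolisable C-11′ of the now rigid trans-fused bicycle to the equatorial allyl epimer (thermodynamic control).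

Step 11
Reactants: 15 right-half oxepane ketone
Product: 17 right-half diacetate (10′R), via dilithium alkoxide 16 (not isolated)
Conditions: MeLi (excess), Et2O/THF, −78 to 0 °C; then Ac2O, −78 °C to rt
Reagents that add atoms: methyllithium, [Li]C; acetic anhydride, CC(=O)OC(C)=O
Why: 1,2-Addition of MeLi from the equatorial direction, the axial trajectory being blocked by the syn-axial C-6′ methyl, gives the axial tertiary alkoxide (10′R), and quenching both lithium alkoxides with acetic anhydride acylates the hindered tertiary oxygen in its reactive alkoxide form together with the C-3′ oxygen.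

Step 12
Reactants: 17 right-half diacetate
Product: 18 right-half aldehyde
Conditions: O3, CH2Cl2/MeOH, −78 °C; then PPh3
Reagents that add atoms: ozone, [O-][O+]=O
Why: Ozonolysis with reductive work-up cleaves the only alkene to the aldehyde (C-12, with C-12′ as its α-carbon) and leaves all stereocentres and both acetates untouched.

Step 13
Reactants: 9 silyl enol ether (6S,7S); 18 right-half aldehyde
Product: 19 aldol adduct (mixture at C-11 and C-12)
Conditions: BF3·OEt2 (1.1 equiv), CH2Cl2, −78 °C; aqueous NaHCO3 work-up
Reagents that add atoms: none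
Why: Mukaiyama aldol addition, in which BF3 activates the aldehyde and the regiodefined silyl enol ether attacks it through C-11 in an open transition state under non-basic conditions that neither enolise the aldehyde nor touch the acetates, the silyl ether or the trisubstituted alkene at −78 °C, unites the two halves through the C-11–C-12 bond; the new centres at C-11 and C-12 are erased in step 14 and C-11 is set in step 18.

Step 14
Reactants: 19 aldol adduct
Product: 21 exocyclic enone (C-11=C-12), via mesylate 20 (not isolated)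
Conditions: MsCl, Et3N, CH2Cl2, 0 °C; then DBU, rt
Reagents that add atoms: none
Why: Mesylation followed by E1cB elimination through the C-10 enolate gives the conjugated alkylidene ketone, whose double-bond geometry is of no consequence because it is hydrogenated in step 18.

Step 15
Reactants: 21 exocyclic enone
Product: 22 hydroxy enone (C-7 OH free)
Conditions: HF·pyridine, THF, 0 °C to rt
Reagents that add atoms: none
Why: Fluoride-driven desilylation frees the C-7 hydroxyl under mildly acidic conditions that leave the acetates, the enone and the trisubstituted alkene intact.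

Step 16
Reactants: 22 hydroxy enone
Product: 23 (3S)-epoxy alcohol
Conditions: L-fructose-derived Shi ketone (0.3 equiv), Oxone (KHSO5), K2CO3, Bu4NHSO4, MeCN/dimethoxymethane/aqueous Na2B4O7 buffer, 0 °C
Reagents that add atoms: potassium peroxymonosulfate (Oxone), [K+].[O-]S(=O)(=O)OO
Why: Shi epoxidation oxidises the electron-rich 2,3-alkene only (the enone double bond is electron-poor and hindered) and the catalyst sets C-3 as (S) under reagent control, remote from the existing centres.

Step 17
Reactants: 23 (3S)-epoxy alcohol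
Product: 24 bis-oxepane enone (left oxepane closed)
Conditions: (+)-camphor-10-sulfonic acid (0.1 equiv), CH2Cl2, 0 °C
Reagents that add atoms: none
Why: The acid protonates the oxirane, the C-2–O bond lengthens in an SN1-like way, the equatorial C-7 hydroxyl captures C-2 with inversion at this non-stereogenic carbon, and proton loss leaves the former epoxide oxygen on C-3 as the free secondary hydroxyl. The closest known reaction type is the acid-catalysed endo-selective hydroxy-epoxide cyclisation of trialkyl epoxides whose more substituted carbon is the distal one. The ring is closed in the 7-endo-tet mode through the O–C-2 bond, giving the trans-fused oxepane on the existing chair cyclohexane. No new stereocentre is created: C-3 keeps the (S) configuration from the Shi epoxidation because its C–O bond is never broken, and the trans ring fusion is already fixed by C-6 and C-7. The step needs 7-endo over 6-exo selectivity, which is secured by the gem-dimethyl C-2 as the only carbon able to stabilise positive charge, by the neopentyl-like hindrance of C-3, and by a non-nucleophilic Brønsted acid in CH2Cl2 that favours the loose cation-like transition state, while the trans-diequatorial C-7 hydroxyl and C-6 chain reach C-2 without strain. Enone, acetates and the right oxepane are inert to catalytic acid at 0 °C, and release of oxirane strain drives the closure.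

Step 18
Reactants: 24 bis-oxepane enone
Product: 25 saturated C-10 ketone (11S)
Conditions: H2 (1 atm), Pd/C (10 wt %), EtOAc, rt
Reagents that add atoms: none
Why: Heterogeneous hydrogenation reduces the only remaining C=C, the enone double bond, from the face opposite the axial C-6 methyl of the rigid trans-fused bicycle, which sets C-11 with its hydrogen anti to that methyl and the side chain equatorial, the arrangement that is also thermodynamically preferred next to the ketone.

Step 19
Reactants: 25 saturated C-10 ketone
Product: 26 CNP0412606.1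
Conditions: Zn dust, CH2Br2, TiCl4, THF/CH2Cl2, 0 °C to rt (reagent pre-formed)
Reagents that add atoms: dibromomethane, BrCBr
Why: Takai–Lombardo methylenation with the non-basic zinc–titanium carbenoid converts the hindered C-10 ketone into the exocyclic methylene without epimerising C-11 and without touching the acetates or the free C-3 hydroxyl; no stereocentre is formed.

Compound list

1 | 1,4-dioxaspiro[4.5]dec-6-en-8-one | O=C1C=CC2(CC1)OCCO2 | starting material
2 | 7-iodo-1,4-dioxaspiro[4.5]dec-6-en-8-one | O=C1C(I)=CC2(CC1)OCCO2 | intermediate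
3 | (S)-7-iodo-1,4-dioxaspiro[4.5]dec-6-en-8-ol | IC1=CC2(CC[C@@H]1O)OCCO2 | intermediate
4 | (S)-tert-butyl[(7-iodo-1,4-dioxaspiro[4.5]dec-6-en-8-yl)oxy]dimethylsilane | IC1=CC2(CC[C@@H]1O[Si](C)(C)C(C)(C)C)OCCO2 | intermediate
5 | (S)-tert-butyldimethyl[(7-methyl-1,4-dioxaspiro[4.5]dec-6-en-8-yl)oxy]silane | CC1=CC2(CC[C@@H]1O[Si](C)(C)C(C)(C)C)OCCO2 | intermediate
6 | (S)-4-(tert-butyldimethylsilyloxy)-3-methylcyclohex-2-en-1-one | CC1=CC(=O)CC[C@@H]1O[Si](C)(C)C(C)(C)C | intermediate
7 | 5-bromo-2-methylpent-2-ene | CC(C)=CCCBr | starting material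
8 | (4-methylpent-3-en-1-yl)magnesium bromide | CC(C)=CCC[Mg]Br | intermediate
9 | tert-butyldimethyl{[(1S,2S)-2-methyl-2-(4-methylpent-3-en-1-yl)-4-(trimethylsilyloxy)cyclohex-3-en-1-yl]oxy}silane | C[Si](C)(C)OC1=C[C@](C)(CCC=C(C)C)[C@@H](O[Si](C)(C)C(C)(C)C)CC1 | intermediate
10 | lithium (3S,4S)-4-(tert-butyldimethylsilyloxy)-3-methyl-3-(4-methylpent-3-en-1-yl)cyclohex-1-en-1-olate | [Li]OC1=C[C@](C)(CCC=C(C)C)[C@@H](O[Si](C)(C)C(C)(C)C)CC1 | intermediate
11 | (3S,4S)-4-(tert-butyldimethylsilyloxy)-3-methyl-3-(4-methylpent-3-en-1-yl)-2-(prop-2-en-1-yl)cyclohexan-1-one, C-2 (C-11′) epimers | C=CCC1C(=O)CC[C@H](O[Si](C)(C)C(C)(C)C)[C@@]1(C)CCC=C(C)C | intermediate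
12 | (3S,4S)-4-hydroxy-3-methyl-3-(4-methylpent-3-en-1-yl)-2-(prop-2-en-1-yl)cyclohexan-1-one, C-2 epimers | C=CCC1C(=O)CC[C@H](O)[C@@]1(C)CCC=C(C)C | intermediate
13 | (3S,4S)-3-{2-[(2S)-3,3-dimethyloxiran-2-yl]ethyl}-4-hydroxy-3-methyl-2-(prop-2-en-1-yl)cyclohexan-1-one, C-2 epimers | C=CCC1C(=O)CC[C@H](O)[C@@]1(C)CC[C@@H]2OC2(C)C | intermediate
14 | (3S,5aS,9aS)-3-hydroxy-2,2,5a-trimethyl-6-(prop-2-en-1-yl)octahydro-1-benzoxepin-7(2H)-one, C-6 (C-11′) epimers | C=CCC1[C@]2(C)CC[C@H](O)C(C)(C)O[C@H]2CCC1=O | intermediate
15 | (3S,5aS,6S,9aS)-3-hydroxy-2,2,5a-trimethyl-6-(prop-2-en-1-yl)octahydro-1-benzoxepin-7(2H)-one (trans-fused; allyl equatorial, cis to the angular methyl) | C=CC[C@H]1[C@]2(C)CC[C@H](O)C(C)(C)O[C@H]2CCC1=O | intermediate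
16 | dilithium (3S,5aS,6S,7R,9aS)-2,2,5a,7-tetramethyl-6-(prop-2-en-1-yl)decahydro-1-benzoxepine-3,7-diolate (tertiary O axial) | C=CC[C@H]1[C@]2(C)CC[C@H](O[Li])C(C)(C)O[C@H]2CC[C@@]1(C)O[Li] | intermediate
17 | (3S,5aS,6S,7R,9aS)-2,2,5a,7-tetramethyl-6-(prop-2-en-1-yl)decahydro-1-benzoxepine-3,7-diyl diacetate | C=CC[C@H]1[C@]2(C)CC[C@H](OC(C)=O)C(C)(C)O[C@H]2CC[C@@]1(C)OC(C)=O | intermediate
18 | (3S,5aS,6S,7R,9aS)-2,2,5a,7-tetramethyl-6-(2-oxoethyl)decahydro-1-benzoxepine-3,7-diyl diacetate | O=CC[C@H]1[C@]2(C)CC[C@H](OC(C)=O)C(C)(C)O[C@H]2CC[C@@]1(C)OC(C)=O | intermediate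
19 | aldol adduct: left (6S,7S)-cyclohexanone (C-10 ketone, C-7 OTBS, C-6 methyl and 4-methylpent-3-enyl) joined at C-11 to the C-12 carbinol of the right-half diacetate; mixture at C-11 and C-12 | CC(C)=CCC[C@]1(C)[C@@H](O[Si](C)(C)C(C)(C)C)CCC(=O)C1C(O)C[C@H]1[C@]2(C)CC[C@H](OC(C)=O)C(C)(C)O[C@H]2CC[C@@]1(C)OC(C)=O | intermediate
20 | C-12 methanesulfonate of 19 | CC(C)=CCC[C@]1(C)[C@@H](O[Si](C)(C)C(C)(C)C)CCC(=O)C1C(OS(C)(=O)=O)C[C@H]1[C@]2(C)CC[C@H](OC(C)=O)C(C)(C)O[C@H]2CC[C@@]1(C)OC(C)=O | intermediate
21 | exocyclic enone: C-10 ketone conjugated with C-11=C-12 (E/Z not defined), C-7 OTBS, (6S,7S), right-half diacetate | CC(C)=CCC[C@]1(C)[C@@H](O[Si](C)(C)C(C)(C)C)CCC(=O)C1=CC[C@H]1[C@]2(C)CC[C@H](OC(C)=O)C(C)(C)O[C@H]2CC[C@@]1(C)OC(C)=O | intermediate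
22 | hydroxy enone: as 21 with free C-7 hydroxyl | CC(C)=CCC[C@]1(C)[C@@H](O)CCC(=O)C1=CC[C@H]1[C@]2(C)CC[C@H](OC(C)=O)C(C)(C)O[C@H]2CC[C@@]1(C)OC(C)=O | intermediate
23 | epoxy alcohol: as 22 with the (3S)-2,3-epoxide | CC1(C)O[C@H]1CC[C@]1(C)[C@@H](O)CCC(=O)C1=CC[C@H]1[C@]2(C)CC[C@H](OC(C)=O)C(C)(C)O[C@H]2CC[C@@]1(C)OC(C)=O | intermediate
24 | bis-oxepane enone: target skeleton with C-10 ketone and C-11=C-12 double bond, free (3S)-hydroxyl, (6S,7S) | O=C1CC[C@@H]2OC(C)(C)[C@@H](O)CC[C@@]2(C)C1=CC[C@H]1[C@]2(C)CC[C@H](OC(C)=O)C(C)(C)O[C@H]2CC[C@@]1(C)OC(C)=O | intermediate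
25 | 10-oxo analogue of the target (C-10 ketone in place of C=CH2), (3S,6S,7S,11S) | O=C1CC[C@@H]2OC(C)(C)[C@@H](O)CC[C@@]2(C)[C@@H]1CC[C@H]1[C@]2(C)CC[C@H](OC(C)=O)C(C)(C)O[C@H]2CC[C@@]1(C)OC(C)=O | intermediate
26 | CNP0412606.1, (3S,6S,7S,11R,3′S,6′S,7′S,10′R,11′S) | C=C1CC[C@@H]2OC(C)(C)[C@@H](O)CC[C@@]2(C)[C@@H]1CC[C@H]1[C@]2(C)CC[C@H](OC(C)=O)C(C)(C)O[C@H]2CC[C@@]1(C)OC(C)=O | target

Step count and risks

Total step count: 19. Longest linear sequence: 19 (steps 1–12 to aldehyde 18, then steps 13–19; enol ether 9 from step 6 re-enters at step 13).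

Steps most likely to fail:

1. Step 17 (key step). The C-7 hydroxyl may attack C-3 in the 6-exo mode, or the protonated oxirane may rearrange by hydride shift, so that closure at C-2 is not clean. The fallback sets out from 23 and removes the ambiguity by making C-3 unreactive. Titanocene monochloride (Cp2TiCl, trivalent titanium, from Cp2TiCl2 and Mn dust, THF) opens the epoxide homolytically at C-2, and β-hydride elimination should give the (3S)-isopropenyl carbinol F1 with the C-3–O bond untouched. Intramolecular oxymercuration with Hg(OCOCF3)2 (divalent mercury; MeCN, then aqueous NaCl) adds the C-7 hydroxyl to C-2, the only cation-stabilising alkene carbon (Markovnikov, seven-membered ring; no six-membered alternative exists because C-3 is saturated), giving the chloromercuriomethyl oxepane F2. Reductive demercuration with Bu3SnH/AIBN, which spares the enone and the acetates, turns the CH2HgCl group into the second C-2 methyl and comes back to the route at 24.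

2. Step 10. The same loss of regiocontrol (6-exo attack at C-3′) may occur in the closure of the right oxepane. The fallback sets out from 13 and follows the same logic. Cp2TiCl (from Cp2TiCl2 and Mn dust, THF) should give the (3′S)-isopropenyl carbinol F3. Hg(OCOCF3)2 (one equivalent, MeCN, then aqueous NaCl) should cyclise the C-7′ hydroxyl onto C-2′ faster than it touches the isolated allyl group, giving the chloromercuriomethyl oxepane F4. Bu3SnH/AIBN then gives 14, which is equilibrated with NaOMe in MeOH as in step 10 and comes back to the route at 15.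

3. Step 11. Enolisation of the hindered ketone may compete with addition, and O-acylation of the syn-axially shielded tertiary alkoxide may stay incomplete. The fallback sets out from 15 and separates the two events. Addition of MeMgBr in the presence of CeCl3 (organocerium addition, which suppresses enolisation; THF, −78 °C) and aqueous work-up should give the isolated tertiary diol F5. Nucleophilic acyl-transfer catalysis on the free alcohols (Ac2O, DMAP, Et3N, CH2Cl2, 40 °C, prolonged) then acetylates both hydroxyls and comes back to the route at 17.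

Further compounds

F1 | step 17 | (3S)-isopropenyl carbinol: 22 with the chain end CH2CH2CH(OH)C(CH3)=CH2 in place of the prenyl terminus | C=C(C)[C@@H](O)CC[C@]1(C)[C@@H](O)CCC(=O)C1=CC[C@H]1[C@]2(C)CC[C@H](OC(C)=O)C(C)(C)O[C@H]2CC[C@@]1(C)OC(C)=O
F2 | step 17 | chloromercuriomethyl oxepane: 24 with one C-2 methyl as CH2HgCl (C-2 epimers) | O=C1CC[C@@H]2OC(C)(C[Hg]Cl)[C@@H](O)CC[C@@]2(C)C1=CC[C@H]1[C@]2(C)CC[C@H](OC(C)=O)C(C)(C)O[C@H]2CC[C@@]1(C)OC(C)=O
F3 | step 10 | (3′S)-isopropenyl carbinol of the right half (C-11′ epimers) | C=CCC1C(=O)CC[C@H](O)[C@@]1(C)CC[C@H](O)C(C)=C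
F4 | step 10 | chloromercuriomethyl oxepane ketone of the right half (C-2′ and C-11′ epimers) | C=CCC1[C@]2(C)CC[C@H](O)C(C)(C[Hg]Cl)O[C@H]2CCC1=O
F5 | step 11 | (3S,5aS,6S,7R,9aS)-2,2,5a,7-tetramethyl-6-(prop-2-en-1-yl)decahydro-1-benzoxepine-3,7-diol | C=CC[C@H]1[C@]2(C)CC[C@H](O)C(C)(C)O[C@H]2CC[C@@]1(C)O
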